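**Assumption:** the target is taken exactly as drawn, that is (S) at the methyl-bearing carbon, Z ylidene, E trisubstituted alkene and the 4-hydroxy tautomer. A sequence run without isolating an intermediate counts as one step.

## Retrosynthetic overview
1. The last bond made is the CH2–CH= bond of the E alkene, by B-alkyl Suzuki coupling. This divides the target into a bis-furan vinyl iodide and a tetronic acid carrying a terminal alkene.
2. The tetronic acid is opened at the lactone C–O bond to a 2-methyl-3,4-dioxo ester, which is the fully oxidised terminal isoprene unit of the presumed biosynthesis. That ester is cut into a chiral alkyllithium and the enolate of diethyl oxalpropionate, which supplies all five carbons of the unit.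
3. The central furan is opened to a γ-keto aldehyde, the oxidation pattern presumed for the second isoprene unit. The keto aldehyde is cut into 3-(2-nitroethyl)furan and an α-methylene aldehyde.
4. The (S)-methyl centre comes from an Evans allylation, the E alkene from a Negishi carboalumination, and the Z ylidene from a thermodynamically controlled dehydration.
5. Ring order: the terminal furan is bought as furan-3-carbaldehyde, the central furan is closed in the left fragment, the tetronic acid is closed in the right fragment, and the two fragments are then joined.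

## Route

Step 1
Reactants: 1 furan-3-carbaldehyde; 2 nitromethane
Product: 3 3-[(E)-2-nitroethenyl]furan
Conditions: NH4OAc (0.3 equiv), MeNO2 (solvent), 95 °C, 2 h
Reagents that add atoms: none
Why: Henry (nitroaldol) condensation, in which the benzylic-type nitroaldol dehydrates spontaneously to the conjugated E-nitroalkene.

Step 2
Reactants: 3 3-[(E)-2-nitroethenyl]furan
Product: 4 3-(2-nitroethyl)furan
Conditions: NaBH4 (2 equiv), THF/MeOH 10:1, 0 °C (3 added slowly); aq NH4Cl
Reagents that add atoms: none
Why: Conjugate hydride reduction of a nitroalkene, in which the furan is inert and slow addition of 3 to excess hydride suppresses nitronate–nitroalkene dimerisation.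

Step 3
Reactants: 5 hex-5-yn-1-ol
Product: 7 (5E)-6-iodo-5-methylhex-5-en-1-ol, via alkenylalane 6 (not isolated)
Conditions: Me3Al (3 equiv), Cp2ZrCl2 (20 mol %), CH2Cl2, 0 °C → rt; I2 (1.2 equiv), THF, −30 °C; aq K2CO3
Reagents that add atoms: trimethylaluminium, C[Al](C)C; iodine, II
Why: Negishi Zr-catalysed carboalumination adds Me–Al syn across the terminal alkyne with methyl on the internal carbon, and iodinolysis proceeds with retention, so the E geometry of the target's trisubstituted alkene is fixed here.

Step 4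
Reactants: 7 (5E)-6-iodo-5-methylhex-5-en-1-ol
Product: 8 (5E)-6-iodo-5-methylhex-5-enal
Conditions: TEMPO (10 mol %), PhI(OAc)2 (1.1 equiv), CH2Cl2, rt
Reagents that add atoms: none
Why: TEMPO/oxoammonium oxidation stops at the aldehyde and leaves the vinyl iodide untouched.

Step 5
Reactants: 8 (5E)-6-iodo-5-methylhex-5-enal
Product: 9 (5E)-6-iodo-5-methyl-2-methylidenehex-5-enal
Conditions: 37% aq HCHO (1.2 equiv), pyrrolidine (10 mol %), EtCO2H (10 mol %), i-PrOH, 45 °C
Reagents that add atoms: formaldehyde, C=O
Why: Organocatalytic Mannich-type α-methylenation, in which the enamine adds to formaldehyde and the amine is then lost by β-elimination, converts the aldehyde into a 2-substituted acrolein under nearly neutral conditions.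

Step 6
Reactants: 4 3-(2-nitroethyl)furan; 9 (5E)-6-iodo-5-methyl-2-methylidenehex-5-enal
Product: 13 2-(furan-3-ylmethyl)-4-[(3E)-4-iodo-3-methylbut-3-en-1-yl]furan, via nitronate salt 10 (not isolated), via adduct nitronate 11 (not isolated), via keto aldehyde 12 (not isolated)
Conditions: 4 (1.3 equiv), NaOMe (1.3 equiv), MeOH, 0 °C; 9, 0 °C → rt, 2 h; poured into 4 M aq H2SO4/MeOH (1:2), −30 °C → 40 °C, 2 h
Reagents that add atoms: water, O
Why: Nitronate Michael addition, Nef reaction and Paal–Knorr cyclodehydration in one pot produce the γ-keto aldehyde that oxidation of the second isoprene unit is presumed to give in nature, and acid closes it to the 2,4-disubstituted furan with only one possible regiochemistry, the transient stereocentre being lost on aromatisation.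

Step 7
Reactants: 14 (4R)-4-benzyl-3-propanoyl-1,3-oxazolidin-2-one; 15 3-iodoprop-1-ene (allyl iodide)
Product: 17 (4R)-4-benzyl-3-[(2S)-2-methylpent-4-enoyl]-1,3-oxazolidin-2-one, via sodium Z-enolate 16 (not isolated)
Conditions: NaHMDS (1.1 equiv), THF, −78 °C; 15 (3 equiv), −78 → −40 °C
Reagents that add atoms: none
Why: Evans asymmetric alkylation, in which the chelated Z-enolate is allylated on the face opposite the benzyl group (dr ≥ 98:2, minor isomer removed by chromatography), sets the only stereocentre of the target as S.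

Step 8
Reactants: 17 (4R)-4-benzyl-3-[(2S)-2-methylpent-4-enoyl]-1,3-oxazolidin-2-one
Product: 18 (2S)-2-methylpent-4-en-1-ol
Conditions: LiBH4 (1.2 equiv), H2O (1 equiv), Et2O, 0 °C
Reagents that add atoms: none
Why: Reductive removal of the auxiliary occurs by hydride attack at the exocyclic imide carbonyl without enolisation, so the α-stereocentre is not epimerised and the alkene is untouched.

Step 9
Reactants: 18 (2S)-2-methylpent-4-en-1-ol
Product: 19 (4S)-5-iodo-4-methylpent-1-ene
Conditions: I2, PPh3, imidazole, Et2O/MeCN 3:1, 0 °C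
Reagents that add atoms: iodine, II
Why: Appel-type (Garegg–Samuelsson) iodination is an SN2 displacement at the primary carbon, so the adjacent stereocentre is not involved.

Step 10
Reactants: 19 (4S)-5-iodo-4-methylpent-1-ene; 20 diethyl 2-methyl-3-oxobutanedioate (diethyl oxalpropionate)
Product: 26 (5Z)-4-hydroxy-3-methyl-5-[(2S)-2-methylpent-4-en-1-ylidene]furan-2(5H)-one, via sodium enolate 21 (not isolated), via alkyllithium 22 (not isolated), via tetrahedral adduct 23 (not isolated), via diketo ester 24 (not isolated), via lactol 25 (not isolated)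
Conditions: 20 (1.3 equiv), NaH, THF, 0 °C; 19, t-BuLi (2.1 equiv), Et2O/pentane, −78 °C; combined at −78 °C, 1 h; AcOH, −78 °C; crude, p-TsOH·H2O (10 mol %), PhMe, 90 °C, EtOH distilled off
Reagents that add atoms: none
Why: Proposed new method: deprotonation locks the ketone and the C1 ester of 20 into an unreactive push–pull enolate, so 22 can only attack the oxalyl ester, where the neighbouring enolate oxygen chelates lithium and holds adduct 23 until the cold acid quench (closest known reaction: mono-addition of RLi/RMgX to dialkyl oxalates giving α-keto esters), and the released 2-methyl-3,4-dioxo ester 24, the oxidised terminal isoprene unit presumed in the biosynthesis, closes under acid to its ring tautomer 25 and loses water to the conjugated ylidene (closest known reaction: ring–chain tautomerism and enol lactonisation of γ-keto acids to γ-ylidene butenolides), with Z favoured thermodynamically because the E isomer suffers A(1,3) strain against the 4-OH and with the stereocentre safe because it is β to the ketone and cannot enolise.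

Step 11
Reactants: 26 (5Z)-4-hydroxy-3-methyl-5-[(2S)-2-methylpent-4-en-1-ylidene]furan-2(5H)-one; 13 2-(furan-3-ylmethyl)-4-[(3E)-4-iodo-3-methylbut-3-en-1-yl]furan
Product: 28 (5Z)-5-[(2S,6E)-9-[5-(furan-3-ylmethyl)furan-3-yl]-2,7-dimethylnon-6-en-1-ylidene]-4-hydroxy-3-methylfuran-2(5H)-one, via bis-boryl adduct 27 (not isolated)
Conditions: 26 (1.2 equiv), 9-BBN-H (2.5 equiv), THF, 0 °C → rt; 13, Pd(dppf)Cl2 (5 mol %), AsPh3 (10 mol %), Cs2CO3 (4 equiv), DMF/H2O, rt; acidic work-up (pH 3)
Reagents that add atoms: none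
Why: In this B-alkyl Suzuki–Miyaura coupling 9-BBN first converts the acidic OH into a borinate and then hydroborates only the monosubstituted alkene at its terminal CH2, and Pd transfers the primary alkyl group to the vinyl iodide with retention of E geometry while aqueous base frees the tetronate, so no stereochemical element is disturbed.

## Compound list
1 | furan-3-carbaldehyde | O=Cc1ccoc1 | starting material
2 | nitromethane | C[N+](=O)[O-] | starting material
3 | 3-[(E)-2-nitroethenyl]furan | O=[N+]([O-])/C=C/c1ccoc1 | intermediate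
4 | 3-(2-nitroethyl)furan | O=[N+]([O-])CCc1ccoc1 | intermediate
5 | hex-5-yn-1-ol | OCCCCC#C | starting material
6 | dimethyl{(1E)-6-[(dimethylalumanyl)oxy]-2-methylhex-1-en-1-yl}alumane | C[Al](C)/C=C(\C)CCCCO[Al](C)C | intermediate
7 | (5E)-6-iodo-5-methylhex-5-en-1-ol | OCCCC/C(C)=C/I | intermediate
8 | (5E)-6-iodo-5-methylhex-5-enal | O=CCCC/C(C)=C/I | intermediate
9 | (5E)-6-iodo-5-methyl-2-methylidenehex-5-enal | O=CC(=C)CC/C(C)=C/I | intermediate
10 | sodium nitronate of 3-(2-nitroethyl)furan | [Na+].[O-][N+]([O-])=CCc1ccoc1 | intermediate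
11 | sodium nitronate of (5E)-2-[3-(furan-3-yl)-2-nitropropyl]-6-iodo-5-methylhex-5-enal (racemic at C2) | [Na+].[O-][N+]([O-])=C(Cc1ccoc1)CC(C=O)CC/C(C)=C/I | intermediate
12 | (5E)-2-[3-(furan-3-yl)-2-oxopropyl]-6-iodo-5-methylhex-5-enal (racemic at C2) | O=CC(CC(=O)Cc1ccoc1)CC/C(C)=C/I | intermediate
13 | 2-(furan-3-ylmethyl)-4-[(3E)-4-iodo-3-methylbut-3-en-1-yl]furan | I/C=C(\C)CCc1coc(Cc2ccoc2)c1 | intermediate
14 | (4R)-4-benzyl-3-propanoyl-1,3-oxazolidin-2-one | CCC(=O)N1[C@H](Cc2ccccc2)COC1=O | starting material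
15 | 3-iodoprop-1-ene | C=CCI | starting material
16 | sodium (Z)-enolate of 14 | [Na+].C/C=C(\[O-])N1[C@H](Cc2ccccc2)COC1=O | intermediate
17 | (4R)-4-benzyl-3-[(2S)-2-methylpent-4-enoyl]-1,3-oxazolidin-2-one | O=C([C@@H](C)CC=C)N1[C@H](Cc2ccccc2)COC1=O | intermediate
18 | (2S)-2-methylpent-4-en-1-ol | OC[C@@H](C)CC=C | intermediate
19 | (4S)-5-iodo-4-methylpent-1-ene | IC[C@@H](C)CC=C | intermediate
20 | diethyl 2-methyl-3-oxobutanedioate | CCOC(=O)C(=O)C(C)C(=O)OCC | starting material
21 | sodium enolate of 20 (sodium 1,4-diethoxy-3-methyl-1,4-dioxobut-2-en-2-olate) | [Na+].CCOC(=O)C([O-])=C(C)C(=O)OCC | intermediate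
22 | [(2R)-2-methylpent-4-en-1-yl]lithium (same spatial arrangement as 19; the descriptor changes only because CH2Li ranks below the allylic CH2) | [Li]C[C@@H](C)CC=C | intermediate
23 | tetrahedral adduct of 22 on the oxalyl ester carbonyl of 21 (lithium sodium dialkoxide, side chain S) | [Li+].[Na+].CCOC([O-])(C[C@@H](C)CC=C)C([O-])=C(C)C(=O)OCC | intermediate
24 | ethyl (6S)-2,6-dimethyl-3,4-dioxonon-8-enoate (C2 epimers/enol) | CCOC(=O)C(C)C(=O)C(=O)C[C@@H](C)CC=C | intermediate
25 | 4,5-dihydroxy-3-methyl-5-[(2S)-2-methylpent-4-en-1-yl]furan-2(5H)-one (C5 epimers) | CC1=C(O)C(O)(C[C@@H](C)CC=C)OC1=O | intermediate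
26 | (5Z)-4-hydroxy-3-methyl-5-[(2S)-2-methylpent-4-en-1-ylidene]furan-2(5H)-one | CC1=C(O)/C(=C/[C@@H](C)CC=C)OC1=O | intermediate
27 | (5Z)-4-[(9-borabicyclo[3.3.1]nonan-9-yl)oxy]-5-[(2S)-5-(9-borabicyclo[3.3.1]nonan-9-yl)-2-methylpentylidene]-3-methylfuran-2(5H)-one | CC1=C(OB2C3CCCC2CCC3)/C(=C/[C@@H](C)CCCB2C3CCCC2CCC3)OC1=O | intermediate
28 | (5Z)-5-[(2S,6E)-9-[5-(furan-3-ylmethyl)furan-3-yl]-2,7-dimethylnon-6-en-1-ylidene]-4-hydroxy-3-methylfuran-2(5H)-one | CC1=C(O)/C(=C/[C@@H](C)CCC/C=C(\C)CCc2coc(Cc3ccoc3)c2)OC1=O | target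

## Step count
- **Total steps:** 11.
- **Longest linear sequence:** 5 steps, either 5 → 7 → 8 → 9 → 13 → 28 or 14 → 17 → 18 → 19 → 26 → 28.

## Steps most likely to fail

**Step 10.**
- Risks: double addition of 22, attack at the wrong carbonyl, or C-acylation to a cyclopentanetrione if base survives the quench.
- The fallback sets out from alkyllithium 22 (made from 19 as before) and builds the dioxo ester from the other side.
- Adding 22 to diethyl oxalate (THF, −78 °C) gives ethyl (4S)-4-methyl-2-oxohept-6-enoate F1.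
- TBSOTf/Et3N then masks the ketone as ethyl (2Z,4S)-2-[(tert-butyldimethylsilyl)oxy]-4-methylhepta-2,6-dienoate F2.
- A crossed Claisen condensation with the lithium enolate of ethyl propanoate (LDA, THF, −78 °C) gives ethyl (4Z,6S)-4-[(tert-butyldimethylsilyl)oxy]-2,6-dimethyl-3-oxonona-4,8-dienoate F3.
- HF·pyridine releases the Z enol, which lactonises onto the ethyl ester, and the route is rejoined at 26.
- In this variant the ylidene geometry is fixed before ring closure, and the propionate carbon–carbon bond is the last one made.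

**Step 6.**
- Risks: polymerisation or double Michael addition of 9, and acid-promoted furan–aldehyde condensation during the Nef stage.
- The fallback sets out from 9 and reverses the roles of the partners.
- Nitromethane 2 (DBU cat., MeCN) adds to 9 to give (5E)-6-iodo-5-methyl-2-(2-nitroethyl)hex-5-enal F4.
- HC(OMe)3 with catalytic p-TsOH gives (1E)-5-(dimethoxymethyl)-1-iodo-2-methyl-7-nitrohept-1-ene F5.
- Henry condensation of F5 with aldehyde 1 (n-BuNH2 cat., PhMe, Dean–Stark) gives 3-[(1E,7E)-4-(dimethoxymethyl)-8-iodo-7-methyl-2-nitroocta-1,7-dien-1-yl]furan F6.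
- Fe powder in AcOH/H2O (70 °C) reduces the nitroalkene to the ketone and cleaves the acetal, so the route is rejoined at keto aldehyde 12, which closes to 13 in the same acidic medium.

**Step 11.**
- Risks: the free tetronic acid consumes borane, and the tetronate may bind boron or palladium and slow transmetalation.
- The fallback sets out from 26 and carries the acid through the coupling in masked form.
- Me2SO4/K2CO3 in acetone gives (5Z)-4-methoxy-3-methyl-5-[(2S)-2-methylpent-4-en-1-ylidene]furan-2(5H)-one F7.
- 9-BBN-H (1.2 equiv) then gives (5Z)-5-[(2S)-5-(9-borabicyclo[3.3.1]nonan-9-yl)-2-methylpentylidene]-4-methoxy-3-methylfuran-2(5H)-one F8.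
- Suzuki coupling of F8 with 13 gives (5Z)-5-[(2S,6E)-9-[5-(furan-3-ylmethyl)furan-3-yl]-2,7-dimethylnon-6-en-1-ylidene]-4-methoxy-3-methylfuran-2(5H)-one F9.
- LiCl in DMF (110 °C) removes the O-methyl group, and the route is rejoined at 28.

## Further compounds
F1 | step 10 | ethyl (4S)-4-methyl-2-oxohept-6-enoate | CCOC(=O)C(=O)C[C@@H](C)CC=C
F2 | step 10 | ethyl (2Z,4S)-2-[(tert-butyldimethylsilyl)oxy]-4-methylhepta-2,6-dienoate | CCOC(=O)/C(O[Si](C)(C)C(C)(C)C)=C/[C@@H](C)CC=C
F3 | step 10 | ethyl (4Z,6S)-4-[(tert-butyldimethylsilyl)oxy]-2,6-dimethyl-3-oxonona-4,8-dienoate | CCOC(=O)C(C)C(=O)/C(O[Si](C)(C)C(C)(C)C)=C/[C@@H](C)CC=C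
F4 | step 6 | (5E)-6-iodo-5-methyl-2-(2-nitroethyl)hex-5-enal | O=CC(CC[N+](=O)[O-])CC/C(C)=C/I
F5 | step 6 | (1E)-5-(dimethoxymethyl)-1-iodo-2-methyl-7-nitrohept-1-ene | COC(OC)C(CC[N+](=O)[O-])CC/C(C)=C/I
F6 | step 6 | 3-[(1E,7E)-4-(dimethoxymethyl)-8-iodo-7-methyl-2-nitroocta-1,7-dien-1-yl]furan | COC(OC)C(C/C(=C\c1ccoc1)[N+](=O)[O-])CC/C(C)=C/I
F7 | step 11 | (5Z)-4-methoxy-3-methyl-5-[(2S)-2-methylpent-4-en-1-ylidene]furan-2(5H)-one | CC1=C(OC)/C(=C/[C@@H](C)CC=C)OC1=O
F8 | step 11 | (5Z)-5-[(2S)-5-(9-borabicyclo[3.3.1]nonan-9-yl)-2-methylpentylidene]-4-methoxy-3-methylfuran-2(5H)-one | CC1=C(OC)/C(=C/[C@@H](C)CCCB2C3CCCC2CCC3)OC1=O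
F9 | step 11 | (5Z)-5-[(2S,6E)-9-[5-(furan-3-ylmethyl)furan-3-yl]-2,7-dimethylnon-6-en-1-ylidene]-4-methoxy-3-methylfuran-2(5H)-one | CC1=C(OC)/C(=C/[C@@H](C)CCC/C=C(\C)CCc2coc(Cc3ccoc3)c2)OC1=O
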